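**Assumption:** the target has no stereocentre and no E/Z-capable double bond, so "single enantiomer" is taken to mean the one achiral compound; the tert-prenyl carbonate is made in-house because its commercial supply is uncertain.

## Retrosynthetic overview
1. Target 13 ⇒ tris-MOM ketone 12 by cleavage of three aryl O–CH2 acetal bonds.
2. 12 ⇒ aryllithium 11 (from phloroglucinol 9 via 10) + diprenylated ester 8 (C-acylation).
3. 8 ⇒ phenol ester 4 + 2 × carbonate 3. The key bond is the aryl O–C(CH3)2 ether bond, formed twice; each ether then passes its C5 unit to the ortho carbon by a [3,3] shift.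
4. 3 ⇒ 2-methylbut-3-en-2-ol 1.
5. No ring is formed: both benzene rings are bought (4 and 9).

## Route

Step 1
Reactants: 1 2-methylbut-3-en-2-ol
Product: 3 tert-butyl 2-methylbut-3-en-2-yl carbonate, via lithium 2-methylbut-3-en-2-olate 2 (not isolated)
Conditions: n-BuLi (1.05 equiv), THF, −78 → 0 °C; Boc2O (1.1 equiv), 0 °C → rt; then aq. NH4Cl
Reagents that add atoms: di-tert-butyl dicarbonate, CC(C)(C)OC(=O)OC(=O)OC(C)(C)C
Why: O-acylation of a pre-formed tertiary lithium alkoxide by Boc2O (nucleophilic acyl substitution) is the standard access to tertiary allylic tert-butyl carbonates; no stereocentre is formed.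

Step 2
Reactants: 4 methyl 3-(4-hydroxyphenyl)propanoate; 3 tert-butyl 2-methylbut-3-en-2-yl carbonate
Product: 8 methyl 3-[4-hydroxy-3,5-bis(3-methylbut-2-en-1-yl)phenyl]propanoate, via first tert-prenyl ether 5 (not isolated), via mono-prenyl phenol 6 (not isolated), via second tert-prenyl ether 7 (not isolated)
Conditions: Pd(PPh3)4 (2 mol%), Eu(fod)3 (10 mol%), PhMe; 3 (1.15 equiv), 0 °C, 1 h, then 60 °C, 4 h; cool, second charge of 3 (1.15 equiv), 0 °C, 1 h, then 60 °C, 6 h
Reagents that add atoms: none
Why: Proposed new method: a one-flask Pd(0)/Eu(III) relay in which Pd(PPh3)4 ionises the tertiary carbonate 3 irreversibly (loss of CO2) to a 1,1-dimethylallyl–Pd cation whose tert-butoxide counter-ion deprotonates the phenol, the phenoxide then closing the key aryl O–C(CH3)2 bond at the more substituted allyl terminus at 0 °C; Eu(fod)3 binds the ether oxygen and lowers the barrier of the aromatic Claisen [3,3] shift so that at 60 °C the ether should empty into the ortho-prenylphenol (a C–C bonded sink) faster than Pd(0) can re-ionise this poor aryloxide leaving group (phenol pKa about 10) and isomerise it to the linear ether, and because the para position is blocked the freed phenol re-enters the same cycle with the second charge of 3 to give the 2,6-diprenyl pattern; the closest known reaction types are the Pd-catalysed decarboxylative O-tert-prenylation of phenols with 2-methylbut-3-en-2-yl carbonates and the separately run thermal or Eu(fod)3-catalysed aromatic Claisen rearrangement of aryl 1,1-dimethylallyl ethers, which to my knowledge have not been merged into a double single-flask relay.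

Step 3
Reactants: 9 phloroglucinol (benzene-1,3,5-triol, anhydrous)
Product: 10 1,3,5-tris(methoxymethoxy)benzene
Conditions: MOMCl (3.6 equiv), i-Pr2NEt (4.5 equiv), CH2Cl2/DMF, 0 °C → rt
Reagents that add atoms: chloromethyl methyl ether (MOMCl), COCCl
Why: Threefold Williamson-type O-alkylation of the phenol with the hard oxocarbenium-type electrophile MOMCl masks the acidic OH groups and installs three ortho-directing groups.

Step 4
Reactants: 10 1,3,5-tris(methoxymethoxy)benzene; 8 methyl 3-[4-hydroxy-3,5-bis(3-methylbut-2-en-1-yl)phenyl]propanoate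
Product: 12 3-[4-hydroxy-3,5-bis(3-methylbut-2-en-1-yl)phenyl]-1-[2,4,6-tris(methoxymethoxy)phenyl]propan-1-one, via aryllithium 11 (not isolated)
Conditions: 10 (2.7 equiv), n-BuLi (2.5 equiv), THF, 0 °C, 1 h; add 8 (1.0 equiv) in THF, −78 → −20 °C; then aq. NH4Cl
Reagents that add atoms: none
Why: Directed ortho-metalation between two OMOM groups gives 11 (every ring C–H is equivalent), the first equivalent only removes the phenolic proton of 8 and returns 10, and nucleophilic acyl substitution on the methyl ester stops at the ketone because a di-ortho-substituted aryl ketone (or its enolate) resists a second attack by the equally hindered aryllithium.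

Step 5
Reactants: 12 3-[4-hydroxy-3,5-bis(3-methylbut-2-en-1-yl)phenyl]-1-[2,4,6-tris(methoxymethoxy)phenyl]propan-1-one
Product: 13 4,2',4',6'-tetrahydroxy-3,5-diprenyldihydrochalcone, i.e. 3-[4-hydroxy-3,5-bis(3-methylbut-2-en-1-yl)phenyl]-1-(2,4,6-trihydroxyphenyl)propan-1-one
Conditions: HCl (1.25 M in MeOH, 3 equiv), MeOH, 25 °C, monitored and stopped at full conversion
Reagents that add atoms: none
Why: Acid-catalysed transacetalisation (MOM ether cleavage) passes the three CH2OCH3 units to methanol as dimethoxymethane, and dilute HCl at 25 °C is mild enough to leave the trisubstituted prenyl alkenes unprotonated.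

## Compound list
1 | 2-methylbut-3-en-2-ol | CC(C)(O)C=C | starting material
2 | lithium 2-methylbut-3-en-2-olate | [Li+].[O-]C(C)(C)C=C | intermediate
3 | tert-butyl 2-methylbut-3-en-2-yl carbonate | C=CC(C)(C)OC(=O)OC(C)(C)C | intermediate
4 | methyl 3-(4-hydroxyphenyl)propanoate | COC(=O)CCc1ccc(O)cc1 | starting material
5 | methyl 3-{4-[(2-methylbut-3-en-2-yl)oxy]phenyl}propanoate | COC(=O)CCc1ccc(OC(C)(C)C=C)cc1 | intermediate
6 | methyl 3-[4-hydroxy-3-(3-methylbut-2-en-1-yl)phenyl]propanoate | COC(=O)CCc1ccc(O)c(CC=C(C)C)c1 | intermediate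
7 | methyl 3-{3-(3-methylbut-2-en-1-yl)-4-[(2-methylbut-3-en-2-yl)oxy]phenyl}propanoate | COC(=O)CCc1ccc(OC(C)(C)C=C)c(CC=C(C)C)c1 | intermediate
8 | methyl 3-[4-hydroxy-3,5-bis(3-methylbut-2-en-1-yl)phenyl]propanoate | COC(=O)CCc1cc(CC=C(C)C)c(O)c(CC=C(C)C)c1 | intermediate
9 | phloroglucinol (benzene-1,3,5-triol) | Oc1cc(O)cc(O)c1 | starting material
10 | 1,3,5-tris(methoxymethoxy)benzene | COCOc1cc(OCOC)cc(OCOC)c1 | intermediate
11 | 2,4,6-tris(methoxymethoxy)phenyllithium | [Li]c1c(OCOC)cc(OCOC)cc1OCOC | intermediate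
12 | 3-[4-hydroxy-3,5-bis(3-methylbut-2-en-1-yl)phenyl]-1-[2,4,6-tris(methoxymethoxy)phenyl]propan-1-one | COCOc1cc(OCOC)c(C(=O)CCc2cc(CC=C(C)C)c(O)c(CC=C(C)C)c2)c(OCOC)c1 | intermediate
13 | 4,2',4',6'-tetrahydroxy-3,5-diprenyldihydrochalcone | CC(C)=CCc1cc(CCC(=O)c2c(O)cc(O)cc2O)cc(CC=C(C)C)c1O | target

## Summary
Total step count: 5. Longest linear sequence: 4 steps (1 → 2 → 4 → 5).

Steps most likely to fail:

**Step 2 (proposed new relay).** Risks are Pd-mediated isomerisation of the tertiary ethers to linear prenyl ethers at 60 °C, inhibition of Eu(fod)3 by tert-butanol or the ester, and over-alkylation of 8. The fallback uses known chemistry only, sets out from 4 and comes back at 8; step 1 is then not needed. Phenol 4 is O-alkylated with 3-chloro-3-methylbut-1-yne (DBU, cat. CuCl2, MeCN, 0 °C) to methyl 3-{4-[(2-methylbut-3-yn-2-yl)oxy]phenyl}propanoate F1. Lindlar semi-hydrogenation (H2, Pd/CaCO3–Pb, quinoline, EtOAc) gives 5, which is isolated and heated on its own (N,N-diethylaniline or PhMe, 120 °C) to 6 by a purely thermal Claisen rearrangement. The same three operations on 6 give methyl 3-{3-(3-methylbut-2-en-1-yl)-4-[(2-methylbut-3-yn-2-yl)oxy]phenyl}propanoate F2, then 7, then 8. The Lindlar catalyst does not touch the trisubstituted prenyl alkene in the second round.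

**Step 4 (aryllithium on a methyl ester).** Risks are enolisation of the ester by the hindered aryllithium and incomplete conversion. The fallback sets out from 8 and comes back at 12. Ester 8 is converted with MeNH(OMe)·HCl and i-PrMgCl (THF, −20 → 0 °C) into 3-[4-hydroxy-3,5-bis(3-methylbut-2-en-1-yl)phenyl]-N-methoxy-N-methylpropanamide F3. Aryllithium 11 (2.5 equiv, THF, −78 → 0 °C) then adds once, the N-methoxy chelate preventing over-addition, and aqueous NH4Cl releases 12.

**Step 5 (MOM cleavage beside ortho-prenylphenol).** The risk is acid-induced cyclisation of the B-ring phenol onto a prenyl group to give a 2,2-dimethylchroman. The fallback replaces the acid-labile group by a fluoride-labile one; it sets out from 9 (and uses 8) and comes back at 13. Phloroglucinol 9 with SEMCl and i-Pr2NEt (CH2Cl2) gives 1,3,5-tris{[2-(trimethylsilyl)ethoxy]methoxy}benzene F4. n-BuLi (THF, 0 °C) gives 2,4,6-tris{[2-(trimethylsilyl)ethoxy]methoxy}phenyllithium F5, which acylates with 8 as in step 4 to 3-[4-hydroxy-3,5-bis(3-methylbut-2-en-1-yl)phenyl]-1-(2,4,6-tris{[2-(trimethylsilyl)ethoxy]methoxy}phenyl)propan-1-one F6. TBAF (THF/DMPU, 50 °C) then removes the three SEM groups without acid and gives 13.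

## Further compounds
F1 | step 2 | methyl 3-{4-[(2-methylbut-3-yn-2-yl)oxy]phenyl}propanoate | COC(=O)CCc1ccc(OC(C)(C)C#C)cc1
F2 | step 2 | methyl 3-{3-(3-methylbut-2-en-1-yl)-4-[(2-methylbut-3-yn-2-yl)oxy]phenyl}propanoate | COC(=O)CCc1ccc(OC(C)(C)C#C)c(CC=C(C)C)c1
F3 | step 4 | 3-[4-hydroxy-3,5-bis(3-methylbut-2-en-1-yl)phenyl]-N-methoxy-N-methylpropanamide | CON(C)C(=O)CCc1cc(CC=C(C)C)c(O)c(CC=C(C)C)c1
F4 | step 5 | 1,3,5-tris{[2-(trimethylsilyl)ethoxy]methoxy}benzene | C[Si](C)(C)CCOCOc1cc(OCOCC[Si](C)(C)C)cc(OCOCC[Si](C)(C)C)c1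
F5 | step 5 | 2,4,6-tris{[2-(trimethylsilyl)ethoxy]methoxy}phenyllithium | [Li]c1c(OCOCC[Si](C)(C)C)cc(OCOCC[Si](C)(C)C)cc1OCOCC[Si](C)(C)C
F6 | step 5 | 3-[4-hydroxy-3,5-bis(3-methylbut-2-en-1-yl)phenyl]-1-(2,4,6-tris{[2-(trimethylsilyl)ethoxy]methoxy}phenyl)propan-1-one | C[Si](C)(C)CCOCOc1cc(OCOCC[Si](C)(C)C)c(C(=O)CCc2cc(CC=C(C)C)c(O)c(CC=C(C)C)c2)c(OCOCC[Si](C)(C)C)c1
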